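**Retrosynthetic overview**

- The target is 6,7,8-trimethoxy-3-(3,4,5-trimethoxyphenyl)chromen-4-one, an achiral isoflavone. The strategy rests on one feature: in ring C the C4 carbonyl sits between aromatic C4a of ring A and the sp2 carbon C3 that bears ring B, so C4 can be brought in as carbon monoxide between an aryl iodide (C4a–I) and a 1-arylvinylboron reagent (C3–B).
- The C2=C3 double bond is made last, by dehydrogenation of the isoflavanone. The O1–C2 bond comes before it, by 6-endo oxa-Michael addition of the C8a phenol to the α-aryl enone. Ring C is the only ring formed; rings A and B are bought.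
- The enone comes from a three-component carbonylative Suzuki–Miyaura coupling that makes C4a–C4 and C4–C3 together.
- The aryl iodide is made from 2,3,4-trimethoxyphenol by MOM protection and directed ortho-lithiation/iodination. The boronate is made from 3,4,5-trimethoxyacetophenone by enol triflation and Miyaura borylation.

Key step: step 5

Remark on the chemistry: locants O1, C2, C3, C4, C4a, C5–C8, C8a are those of the chromen-4-one core. The isoflavanone of step 6 is taken as the racemate, since its single stereocentre (C3) becomes sp2 in step 7.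

**Route**

Step 1
Reactants: 1 2,3,4-trimethoxyphenol
Product: 2 1,2,3-trimethoxy-4-(methoxymethoxy)benzene
Conditions: MOMCl (1.3 equiv), iPr2NEt (2 equiv), CH2Cl2, 0 °C to rt
Reagents that add atoms: chloromethyl methyl ether (MOMCl), COCCl
Why: O-alkylation of the phenol by the reactive α-chloro ether under amine base (Williamson-type ether formation) should be clean and installs an acetal that serves both as protecting group and as the directing group for step 2.

Step 2
Reactants: 2 1,2,3-trimethoxy-4-(methoxymethoxy)benzene
Product: 4 1-iodo-3,4,5-trimethoxy-2-(methoxymethoxy)benzene, via aryllithium 3 (not isolated)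
Conditions: n-BuLi (1.2 equiv), TMEDA (1.2 equiv), THF, 0 °C, 1 h; then I2 (1.3 equiv) in THF, −78 °C to rt
Reagents that add atoms: iodine, II
Why: In this directed ortho-metalation the chelating OMOM group outranks a methoxy group as director, so lithiation should occur at the one free position next to it (the future C4a) and iodine then traps the aryllithium at that carbon.

Step 3
Reactants: 5 3,4,5-trimethoxyacetophenone
Product: 7 1-(3,4,5-trimethoxyphenyl)ethenyl trifluoromethanesulfonate, via potassium enolate 6 (not isolated)
Conditions: KN(SiMe3)2 (1.1 equiv), THF, −78 °C (ketone added to the base); then PhNTf2 (1.1 equiv), −78 to 0 °C; chromatography on Et3N-deactivated silica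
Reagents that add atoms: N-phenylbis(trifluoromethanesulfonimide) (PhNTf2), O=S(=O)(N(c1ccccc1)S(=O)(=O)C(F)(F)F)C(F)(F)F
Why: The methyl ketone has a single enolisable position, and O-sulfonylation of its potassium enolate by the triflimide (enol triflate formation) is the standard entry to 1-arylvinyl triflates, with no regio- or stereochemical question.

Step 4
Reactants: 7 1-(3,4,5-trimethoxyphenyl)ethenyl trifluoromethanesulfonate; 8 bis(pinacolato)diboron
Product: 9 4,4,5,5-tetramethyl-2-[1-(3,4,5-trimethoxyphenyl)ethenyl]-1,3,2-dioxaborolane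
Conditions: PdCl2(PPh3)2 (3 mol %), PPh3 (6 mol %), KOPh (1.5 equiv), toluene, 50 °C
Reagents that add atoms: none
Why: In this Miyaura borylation of an alkenyl triflate the palladium phenoxide formed after oxidative addition transmetalates with the diboron reagent, and the weak phenoxide base should hold back Suzuki coupling of the new boronate with unreacted triflate.

Step 5
Reactants: 4 1-iodo-3,4,5-trimethoxy-2-(methoxymethoxy)benzene; 9 4,4,5,5-tetramethyl-2-[1-(3,4,5-trimethoxyphenyl)ethenyl]-1,3,2-dioxaborolane; 10 carbon monoxide
Product: 11 1-[3,4,5-trimethoxy-2-(methoxymethoxy)phenyl]-2-(3,4,5-trimethoxyphenyl)prop-2-en-1-one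
Conditions: PdCl2(PPh3)2 (5 mol %), K2CO3 (3 equiv), BHT (cat.), anisole/H2O (20:1), CO (5 bar), 80 °C; 9 (1.3 equiv)
Reagents that add atoms: none
Why: Zerovalent palladium inserts into the C4a–I bond of 4, CO coordinates and the electron-rich aryl group migrates onto it to give an aroylpalladium iodide, the carbonate-activated boronate 9 transfers its 1-arylvinyl group, and reductive elimination forms C4–C3 and releases the catalyst, so that C4a–C4 and C4–C3 are made in one operation. The closest known reaction type is the carbonylative Suzuki–Miyaura coupling of aryl iodides with aryl- and alkenylboron reagents to diaryl ketones and aryl vinyl ketones. No ring is closed and no stereocentre is formed. The selectivity needed is carbonylative over direct coupling: the ortho-alkoxy, electron-rich arylpalladium species should take up CO quickly, the hindered 1,1-disubstituted boronate should transmetalate slowly, and several bar of CO should hold palladium at the acyl stage before the boron reagent intercepts it. The MOM ether keeps the C8a oxygen from attacking the acylpalladium species or the product enone, and the weak base with BHT is meant to limit protodeboronation and oligomerisation of the α-aryl enone.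

Step 6
Reactants: 11 1-[3,4,5-trimethoxy-2-(methoxymethoxy)phenyl]-2-(3,4,5-trimethoxyphenyl)prop-2-en-1-one
Product: 13 (±)-6,7,8-trimethoxy-3-(3,4,5-trimethoxyphenyl)chroman-4-one, via free phenol 12 (not isolated)
Conditions: 3 M aq. HCl, THF, 50 °C; aq. NaHCO3 work-up
Reagents that add atoms: none
Why: Acid hydrolysis of the MOM acetal frees the C8a phenol, which should add 6-endo-trig to the unhindered terminal CH2 of the enone (intramolecular oxa-Michael addition, the ring closure of the classical isoflavanone synthesis); the C3 stereocentre arises without control on protonation of the enol, so a racemate is expected, and it is removed in step 7.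

Step 7
Reactants: 13 (±)-6,7,8-trimethoxy-3-(3,4,5-trimethoxyphenyl)chroman-4-one
Product: 14 6,7,8-trimethoxy-3-(3,4,5-trimethoxyphenyl)chromen-4-one
Conditions: DDQ (1.5 equiv), 1,4-dioxane, reflux
Reagents that add atoms: none
Why: DDQ dehydrogenation of a chroman-4-one should proceed by hydride abstraction from C2 of the enol, giving a cation stabilised by O1, followed by proton loss to the C2=C3 bond conjugated with the C4 carbonyl and ring B, which also erases the C3 stereocentre.

**Compound list**

1 | 2,3,4-trimethoxyphenol | COc1ccc(O)c(OC)c1OC | starting material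
2 | 1,2,3-trimethoxy-4-(methoxymethoxy)benzene | COCOc1ccc(OC)c(OC)c1OC | intermediate
3 | [3,4,5-trimethoxy-2-(methoxymethoxy)phenyl]lithium | [Li]c1cc(OC)c(OC)c(OC)c1OCOC | intermediate
4 | 1-iodo-3,4,5-trimethoxy-2-(methoxymethoxy)benzene | COCOc1c(I)cc(OC)c(OC)c1OC | intermediate
5 | 3,4,5-trimethoxyacetophenone | CC(=O)c1cc(OC)c(OC)c(OC)c1 | starting material
6 | potassium 1-(3,4,5-trimethoxyphenyl)ethenolate | [K+].[O-]C(=C)c1cc(OC)c(OC)c(OC)c1 | intermediate
7 | 1-(3,4,5-trimethoxyphenyl)ethenyl trifluoromethanesulfonate | C=C(OS(=O)(=O)C(F)(F)F)c1cc(OC)c(OC)c(OC)c1 | intermediate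
8 | bis(pinacolato)diboron | CC1(C)OB(OC1(C)C)B1OC(C)(C)C(C)(C)O1 | starting material
9 | 4,4,5,5-tetramethyl-2-[1-(3,4,5-trimethoxyphenyl)ethenyl]-1,3,2-dioxaborolane | C=C(B1OC(C)(C)C(C)(C)O1)c1cc(OC)c(OC)c(OC)c1 | intermediate
10 | carbon monoxide | [C-]#[O+] | starting material
11 | 1-[3,4,5-trimethoxy-2-(methoxymethoxy)phenyl]-2-(3,4,5-trimethoxyphenyl)prop-2-en-1-one | COCOc1c(C(=O)C(=C)c2cc(OC)c(OC)c(OC)c2)cc(OC)c(OC)c1OC | intermediate
12 | 1-(2-hydroxy-3,4,5-trimethoxyphenyl)-2-(3,4,5-trimethoxyphenyl)prop-2-en-1-one | C=C(C(=O)c1cc(OC)c(OC)c(OC)c1O)c1cc(OC)c(OC)c(OC)c1 | intermediate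
13 | (±)-6,7,8-trimethoxy-3-(3,4,5-trimethoxyphenyl)chroman-4-one (racemic) | COc1cc(C2COc3c(OC)c(OC)c(OC)cc3C2=O)cc(OC)c1OC | intermediate
14 | 6,7,8-trimethoxy-3-(3,4,5-trimethoxyphenyl)chromen-4-one | COc1cc(-c2coc3c(OC)c(OC)c(OC)cc3c2=O)cc(OC)c1OC | target

**Step count and risks**

Total steps: 7. Longest linear sequence: 5 steps (steps 1, 2, 5, 6, 7 from phenol 1; equally steps 3, 4, 5, 6, 7 from ketone 5).

Steps most likely to fail:

1. Step 5. Transmetalation of the hindered boronate may be too slow, so that protodeboronation or hydroxycarbonylation of the aroylpalladium species takes over. Direct coupling without CO uptake may also compete, and the product enone may oligomerise under base. The fallback builds the same two bonds one after the other and takes C4 from DMF instead of CO. It sets out from MOM ether 2 and triflate 7 and comes back at enone 11. Compound 2 is lithiated to 3 as in step 2 and quenched with DMF to give 3,4,5-trimethoxy-2-(methoxymethoxy)benzaldehyde F1. Nozaki–Hiyama–Kishi coupling of F1 with 7 (CrCl2 in excess, NiCl2 cat., DMF, rt) should give the allylic alcohol (±)-1-[3,4,5-trimethoxy-2-(methoxymethoxy)phenyl]-2-(3,4,5-trimethoxyphenyl)prop-2-en-1-ol F2. Oxidation of this allylic and benzylic alcohol with MnO2 in CH2Cl2 gives 11.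

2. Step 4. The new boronate may couple with unreacted triflate to the 2,3-diarylbutadiene, or the triflate may be hydrolysed back to the ketone under phenoxide. The fallback is a Shapiro borylation that avoids the triflate; it sets out from ketone 5 and comes back at boronate 9. Condensation of 5 with 2,4,6-triisopropylbenzenesulfonohydrazide (THF, cat. HCl, rt) gives the hydrazone N'-[1-(3,4,5-trimethoxyphenyl)ethylidene]-2,4,6-triisopropylbenzenesulfonohydrazide F3. Treatment with n-BuLi (2.1 equiv, THF, −78 to 0 °C) expels sulfinate and nitrogen to give [1-(3,4,5-trimethoxyphenyl)ethenyl]lithium F4. Trapping at −78 °C with 2-isopropoxy-4,4,5,5-tetramethyl-1,3,2-dioxaborolane gives 9.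

3. Step 6. The enone, once exposed in acid, may be hydrated or oligomerise before the ring closes, and the electron-rich rings may be hydroxymethylated by the formaldehyde released. The fallback masks the enone as a Mannich base during the acid step; it sets out from enone 11 and comes back at isoflavanone 13. Aza-Michael addition of dimethylamine (THF, rt) gives (±)-3-(dimethylamino)-1-[3,4,5-trimethoxy-2-(methoxymethoxy)phenyl]-2-(3,4,5-trimethoxyphenyl)propan-1-one F5. Aqueous HCl in THF removes the MOM group from the ammonium salt to give (±)-3-(dimethylamino)-1-(2-hydroxy-3,4,5-trimethoxyphenyl)-2-(3,4,5-trimethoxyphenyl)propan-1-one F6. Warming F6 with Na2CO3 in aqueous ethanol eliminates dimethylamine, and the phenoxide closes onto the regenerated enone to give 13, as in the classical Mannich-base synthesis of isoflavanones.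

**Further compounds**

F1 | step 5 | 3,4,5-trimethoxy-2-(methoxymethoxy)benzaldehyde | COCOc1c(C=O)cc(OC)c(OC)c1OC
F2 | step 5 | (±)-1-[3,4,5-trimethoxy-2-(methoxymethoxy)phenyl]-2-(3,4,5-trimethoxyphenyl)prop-2-en-1-ol | COCOc1c(C(O)C(=C)c2cc(OC)c(OC)c(OC)c2)cc(OC)c(OC)c1OC
F3 | step 4 | N'-[(1E)-1-(3,4,5-trimethoxyphenyl)ethylidene]-2,4,6-triisopropylbenzenesulfonohydrazide | C/C(=N\NS(=O)(=O)c1c(C(C)C)cc(C(C)C)cc1C(C)C)c1cc(OC)c(OC)c(OC)c1
F4 | step 4 | [1-(3,4,5-trimethoxyphenyl)ethenyl]lithium | [Li]C(=C)c1cc(OC)c(OC)c(OC)c1
F5 | step 6 | (±)-3-(dimethylamino)-1-[3,4,5-trimethoxy-2-(methoxymethoxy)phenyl]-2-(3,4,5-trimethoxyphenyl)propan-1-one | CN(C)CC(C(=O)c1cc(OC)c(OC)c(OC)c1OCOC)c1cc(OC)c(OC)c(OC)c1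
F6 | step 6 | (±)-3-(dimethylamino)-1-(2-hydroxy-3,4,5-trimethoxyphenyl)-2-(3,4,5-trimethoxyphenyl)propan-1-one | CN(C)CC(C(=O)c1cc(OC)c(OC)c(OC)c1O)c1cc(OC)c(OC)c(OC)c1
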